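## Retrosynthetic overview

- The target comes from its 3,4-O-isopropylidene derivative, which comes from the corresponding aryl ketone by a 1,3-syn, chelation-controlled hydride reduction (C1′ is set from C3′).
- The C1′–C2′ bond is made in a light-driven ring-opening acylation. β-Scission of the anomeric alkoxy radical of a 1-C-tridecyl-2-deoxy-L-fucopyranose hemiketal turns O5–C1 into the C5′ tetradecanoate and C2 into a primary radical, which nickel joins to the bis-oxazole carboxylic acid.
- The hemiketal comes from C1-lithiation/alkylation/hydration of 3,4-O-isopropylidene-L-fucal, made from 3,4-di-O-acetyl-L-fucal, which supplies C3′, C4′ and C5′.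
- The bis-oxazole acid comes from Negishi coupling of (oxazol-5-ylmethyl)zinc chloride with ethyl 2-chlorooxazole-4-carboxylate, then saponification.
- Rings: both oxazoles are bought intact and no ring of the target is built. The dioxolane protecting ring is formed in step 2 and removed in step 8; the pyranose ring is opened in step 6.

Assumption: 3,4-di-O-acetyl-L-fucal (the commercial glycal of L-fucose), 1-bromotridecane, 5-(chloromethyl)oxazole and ethyl 2-chlorooxazole-4-carboxylate are taken as purchasable.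

Abbreviations: dF(CF3)ppy = cyclometalated 2-(2,4-difluorophenyl)-5-(trifluoromethyl)pyridine; d(CF3)bpy = 5,5′-bis(trifluoromethyl)-2,2′-bipyridine; dtbbpy = 4,4′-di-tert-butyl-2,2′-bipyridine; dme = 1,2-dimethoxyethane; PPTS = pyridinium p-toluenesulfonate; SPhos = 2-dicyclohexylphosphino-2′,6′-dimethoxybiphenyl. Primed locants refer to the hexyl chain of the target (C1′ = carbinol carbon on the oxazole, C6′ = methyl).

## Route

Step 1
Reactants: 1 3,4-di-O-acetyl-L-fucal
Product: 2 L-fucal
Conditions: K2CO3 (0.1 equiv), MeOH, rt, 2 h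
Reagents that add atoms: none
Why: Zemplén-type base-catalysed transesterification removes both acetates without touching the acid-sensitive enol ether, and the three purchased stereocentres (C3, C4, C5) are not involved.

Step 2
Reactants: 2 L-fucal
Product: 3 3,4-O-isopropylidene-L-fucal
Conditions: Me2C(OMe)2 (3 equiv), PPTS (5 mol%), acetone, 0 °C → rt
Reagents that add atoms: 2,2-dimethoxypropane (COC(C)(C)OC)
Why: Acid-catalysed transacetalisation closes a dioxolane on the cis-3,4-diol, and the weak acid PPTS avoids protonation of the glycal double bond; no stereocentre changes.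

Step 3
Reactants: 3 3,4-O-isopropylidene-L-fucal; 4 1-bromotridecane
Product: 7 2,6-dideoxy-3,4-O-isopropylidene-1-C-tridecyl-L-lyxo-hexopyranose (cyclic hemiketal; anomeric mixture), via 1-lithio glycal 5 (not isolated), via 1-C-tridecyl glycal 6 (not isolated)
Conditions: t-BuLi (1.6 equiv), THF, −78 → 0 °C; 4 (1.5 equiv), DMPU, −78 °C → rt; then PPTS (10 mol%), THF/H2O (5:1), rt
Reagents that add atoms: water (O)
Why: Vinylic C1–H lithiation of the glycal gives an α-alkoxy vinyllithium that is alkylated (SN2) by the primary bromide, and the resulting electron-rich trisubstituted enol ether undergoes Markovnikov acid-catalysed hydration through the tertiary oxocarbenium ion to the hemiketal; the acetonide survives PPTS, and the new anomeric centre (mainly OH axial, tridecyl equatorial) is destroyed in step 6.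

Step 4
Reactants: 8 5-(chloromethyl)-1,3-oxazole; 9 ethyl 2-chloro-1,3-oxazole-4-carboxylate
Product: 11 ethyl 2-(1,3-oxazol-5-ylmethyl)-1,3-oxazole-4-carboxylate, via organozinc chloride 10 (not isolated)
Conditions: Zn dust, LiCl, THF, 25 °C; then 9, Pd(OAc)2 (2 mol%), SPhos (4 mol%), THF, 25 → 50 °C
Reagents that add atoms: none
Why: LiCl-assisted zinc insertion into the heterobenzylic chloride followed by Negishi coupling at the activated C2–Cl of the oxazole ester; the neutral organozinc tolerates the ester and the acidic oxazole C2–H that would quench lithium or magnesium reagents.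

Step 5
Reactants: 11 ethyl 2-(1,3-oxazol-5-ylmethyl)-1,3-oxazole-4-carboxylate
Product: 13 2-(1,3-oxazol-5-ylmethyl)-1,3-oxazole-4-carboxylic acid, via lithium carboxylate 12 (not isolated)
Conditions: LiOH·H2O (1.5 equiv), THF/H2O (3:1), 0 °C → rt; then 1 M HCl to pH 3
Reagents that add atoms: lithium hydroxide ([Li+].[OH-])
Why: Saponification (acyl substitution by hydroxide) followed by acidification, a routine hydrolysis for oxazole-4-carboxylates.

Step 6
Reactants: 7 2,6-dideoxy-3,4-O-isopropylidene-1-C-tridecyl-L-lyxo-hexopyranose; 13 2-(1,3-oxazol-5-ylmethyl)-1,3-oxazole-4-carboxylic acid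
Product: 15 (1S)-1-[(4R,5S)-2,2-dimethyl-5-{2-[2-(1,3-oxazol-5-ylmethyl)-1,3-oxazol-4-yl]-2-oxoethyl}-1,3-dioxolan-4-yl]ethyl tetradecanoate, via mixed anhydride 14 (not isolated)
Conditions: 13 (1.5 equiv), dimethyl dicarbonate (1.6 equiv), 2,4,6-collidine (2 equiv), MeCN/PhCF3 (1:1), rt, 30 min; then 7 (1 equiv), [Ir(dF(CF3)ppy)2(5,5′-d(CF3)bpy)]PF6 (2 mol%), NiBr2·dme (10 mol%), dtbbpy (12 mol%), 450 nm LEDs, 25 °C, Ar
Reagents that add atoms: none
Why: Proposed new method: a photochemical ring-opening acylation in which the excited trivalent-iridium photocatalyst and collidine take an electron and a proton from the hemiketal O–H of 7 (concerted proton-coupled electron transfer), the anomeric alkoxy radical undergoes β-scission of the endocyclic C1–C2 bond (the only C–C bond antiperiplanar to a ring-oxygen lone pair when OH is axial and tridecyl equatorial, with cleavage also releasing the strain of the cis-fused bicycle and giving an open Z-ester, not a δ-lactone) so that O5 emerges as the tetradecanoate and C2 as a primary radical, and this radical is captured by the acyl–nickel species formed by oxidative addition of zerovalent nickel into mixed anhydride 14 and reductively eliminated as the ketone, the reduced photocatalyst returning nickel to the zerovalent state; no stereocentre is touched, and the closest known reaction types are the proton-coupled-electron-transfer ring-opening arylation of tertiary cycloalkanols under nickel/photoredox catalysis, the hypoiodite fragmentation of sugar lactols to iodo formates, and nickel/photoredox ketone synthesis from carboxylic acids activated in situ plus alkyl radical precursors.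

Step 7
Reactants: 15 (1S)-1-[(4R,5S)-2,2-dimethyl-5-{2-[2-(1,3-oxazol-5-ylmethyl)-1,3-oxazol-4-yl]-2-oxoethyl}-1,3-dioxolan-4-yl]ethyl tetradecanoate
Product: 16 (1S)-1-[(4R,5S)-5-{(2R)-2-hydroxy-2-[2-(1,3-oxazol-5-ylmethyl)-1,3-oxazol-4-yl]ethyl}-2,2-dimethyl-1,3-dioxolan-4-yl]ethyl tetradecanoate
Conditions: LiI (5 equiv), LiAlH(OtBu)3 (2.5 equiv), Et2O, −78 °C; aq. potassium sodium tartrate work-up
Reagents that add atoms: none
Why: Chelation-controlled reduction of a β-alkoxy ketone: Li+ bridges the ketone oxygen and the dioxolane oxygen on C3′ (assisted by the oxazole nitrogen) in a six-membered chelate, and hydride adds to the face opposite the C3′ substituent to give the 1,3-syn (1′R) alcohol, while the hindered alkoxyaluminium hydride leaves the ester alone at −78 °C; any minor 1′S epimer is removed by chromatography.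

Step 8
Reactants: 16 (1S)-1-[(4R,5S)-5-{(2R)-2-hydroxy-2-[2-(1,3-oxazol-5-ylmethyl)-1,3-oxazol-4-yl]ethyl}-2,2-dimethyl-1,3-dioxolan-4-yl]ethyl tetradecanoate
Product: 17 (2S,3S,4S,6R)-3,4,6-trihydroxy-6-[2-(1,3-oxazol-5-ylmethyl)-1,3-oxazol-4-yl]hexan-2-yl tetradecanoate
Conditions: AcOH/H2O (4:1), 45 °C
Reagents that add atoms: none
Why: Acid-catalysed acetal hydrolysis frees the C3′/C4′ diol; the secondary tetradecanoate and both oxazoles are stable to aqueous acetic acid, acyl migration is slow under acidic conditions, and no stereocentre is affected.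

## Compound list

1 | 3,4-di-O-acetyl-L-fucal (3,4-di-O-acetyl-1,5-anhydro-2,6-dideoxy-L-lyxo-hex-1-enitol) | C1=C[C@H](OC(C)=O)[C@H](OC(C)=O)[C@H](C)O1 | starting material
2 | L-fucal ((2S,3S,4S)-2-methyl-3,4-dihydro-2H-pyran-3,4-diol) | C1=C[C@H](O)[C@H](O)[C@H](C)O1 | intermediate
3 | 3,4-O-isopropylidene-L-fucal (1,5-anhydro-2,6-dideoxy-3,4-O-isopropylidene-L-lyxo-hex-1-enitol) | C1=C[C@@H]2OC(C)(C)O[C@@H]2[C@H](C)O1 | intermediate
4 | 1-bromotridecane | CCCCCCCCCCCCCBr | starting material
5 | 1-lithio-3,4-O-isopropylidene-L-fucal (lithium on the enol-ether carbon C1) | [Li]C1=C[C@@H]2OC(C)(C)O[C@@H]2[C@H](C)O1 | intermediate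
6 | 3,4-O-isopropylidene-1-C-tridecyl-L-fucal (tridecyl on C1 of the glycal) | CCCCCCCCCCCCCC1=C[C@@H]2OC(C)(C)O[C@@H]2[C@H](C)O1 | intermediate
7 | 2,6-dideoxy-3,4-O-isopropylidene-1-C-tridecyl-L-lyxo-hexopyranose (cyclic hemiketal, anomeric carbon unspecified, in equilibrium with the open 5-hydroxy ketone) | CCCCCCCCCCCCCC1(O)C[C@@H]2OC(C)(C)O[C@@H]2[C@H](C)O1 | intermediate
8 | 5-(chloromethyl)-1,3-oxazole | ClCc1cnco1 | starting material
9 | ethyl 2-chloro-1,3-oxazole-4-carboxylate | CCOC(=O)c1coc(Cl)n1 | starting material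
10 | (1,3-oxazol-5-ylmethyl)zinc chloride | Cl[Zn]Cc1cnco1 | intermediate
11 | ethyl 2-(1,3-oxazol-5-ylmethyl)-1,3-oxazole-4-carboxylate | CCOC(=O)c1coc(Cc2cnco2)n1 | intermediate
12 | lithium 2-(1,3-oxazol-5-ylmethyl)-1,3-oxazole-4-carboxylate | [Li+].[O-]C(=O)c1coc(Cc2cnco2)n1 | intermediate
13 | 2-(1,3-oxazol-5-ylmethyl)-1,3-oxazole-4-carboxylic acid | OC(=O)c1coc(Cc2cnco2)n1 | intermediate
14 | methyl carbonic 2-(1,3-oxazol-5-ylmethyl)-1,3-oxazole-4-carboxylic anhydride | COC(=O)OC(=O)c1coc(Cc2cnco2)n1 | intermediate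
15 | (1S)-1-[(4R,5S)-2,2-dimethyl-5-{2-[2-(1,3-oxazol-5-ylmethyl)-1,3-oxazol-4-yl]-2-oxoethyl}-1,3-dioxolan-4-yl]ethyl tetradecanoate | CCCCCCCCCCCCCC(=O)O[C@@H](C)[C@H]1OC(C)(C)O[C@H]1CC(=O)c2coc(Cc3cnco3)n2 | intermediate
16 | (1S)-1-[(4R,5S)-5-{(2R)-2-hydroxy-2-[2-(1,3-oxazol-5-ylmethyl)-1,3-oxazol-4-yl]ethyl}-2,2-dimethyl-1,3-dioxolan-4-yl]ethyl tetradecanoate | CCCCCCCCCCCCCC(=O)O[C@@H](C)[C@H]1OC(C)(C)O[C@H]1C[C@@H](O)c2coc(Cc3cnco3)n2 | intermediate
17 | (2S,3S,4S,6R)-3,4,6-trihydroxy-6-[2-(1,3-oxazol-5-ylmethyl)-1,3-oxazol-4-yl]hexan-2-yl tetradecanoate | CCCCCCCCCCCCCC(=O)O[C@@H](C)[C@@H](O)[C@@H](O)C[C@@H](O)c1coc(Cc2cnco2)n1 | target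

## Step count and risks

Total steps: 8. Longest linear sequence: 6 (steps 1, 2, 3, 6, 7, 8 from compound 1); steps 4 and 5 form the convergent branch.

**Step 6 (proposed new step).** Possible failures:
- β-scission on the wrong side, losing the tridecyl chain as a dodecyl radical and leaving the lactone;
- activation of the secondary OH of the open-chain tautomer of 7, or its O-acylation by 14;
- inefficient capture of the unstabilised primary radical by nickel.

The fallback uses known chemistry in which the fragmentation can only cleave C1–C2. It sets out from glycal acetonide 3 and acid 13 and comes back at ketone 15. Hydration of 3 (PPh3·HBr cat., THF/H2O) gives 2,6-dideoxy-3,4-O-isopropylidene-L-lyxo-hexopyranose F1. Hypoiodite fragmentation of this lactol (PhI(OAc)2, I2, CH2Cl2, visible light) gives (1S)-1-[(4R,5R)-5-(iodomethyl)-2,2-dimethyl-1,3-dioxolan-4-yl]ethyl formate F2. Acid 13 is converted with 2,2′-dipyridyl disulfide and PPh3 into S-pyridin-2-yl 2-(1,3-oxazol-5-ylmethyl)-1,3-oxazole-4-carbothioate F3. Nickel-catalysed reductive cross-electrophile coupling of F2 with F3 (NiCl2·dme, dtbbpy, Zn, DMA) gives the formate of the keto alcohol F4. KHCO3 in MeOH removes the formate to give the C5′-hydroxy ketone F5, which is in equilibrium with its cyclic hemiketal. Tetradecanoyl chloride, pyridine and DMAP acylate the open form to give 15.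

**Step 7.** The chelate through a dioxolane oxygen may give only modest syn selectivity. The fallback relies on boron-directed reduction of a free β-hydroxy ketone; it sets out from 15 and comes back at target 17. Brief hydrolysis of the acetonide (AcOH/H2O, rt to 40 °C, short contact to avoid furan formation) gives (2S,3S,4S)-3,4-dihydroxy-6-oxo-6-[2-(1,3-oxazol-5-ylmethyl)-1,3-oxazol-4-yl]hexan-2-yl tetradecanoate F6. Narasaka–Prasad reduction (Et2BOMe, NaBH4, THF/MeOH, −78 °C) through the boron chelate of the C3′ hydroxyl and the ketone then gives the 1,3-syn diol, which is 17 itself.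

**Step 3.** Alkylation of the hindered 1-lithio glycal with a long-chain bromide may be sluggish, and hydration must spare the acetonide. The fallback builds the hemiketal by carbonyl addition; it sets out from 3 and 4 and comes back at 7. Hydration of 3 gives the same lactol F1 as above. Oxidation (TEMPO cat., PhI(OAc)2, CH2Cl2) gives 2,6-dideoxy-3,4-O-isopropylidene-L-lyxo-hexono-1,5-lactone F7. Mono-addition of tridecylmagnesium bromide F8 (from 4 and Mg, THF) at −78 °C gives hemiketal 7.

## Further compounds

F1 | step 6 | 2,6-dideoxy-3,4-O-isopropylidene-L-lyxo-hexopyranose (lactol, anomeric mixture) | OC1C[C@@H]2OC(C)(C)O[C@@H]2[C@H](C)O1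
F2 | step 6 | (1S)-1-[(4R,5R)-5-(iodomethyl)-2,2-dimethyl-1,3-dioxolan-4-yl]ethyl formate | O=CO[C@@H](C)[C@H]1OC(C)(C)O[C@H]1CI
F3 | step 6 | S-pyridin-2-yl 2-(1,3-oxazol-5-ylmethyl)-1,3-oxazole-4-carbothioate | O=C(Sc1ccccn1)c2coc(Cc3cnco3)n2
F4 | step 6 | (1S)-1-[(4R,5S)-2,2-dimethyl-5-{2-[2-(1,3-oxazol-5-ylmethyl)-1,3-oxazol-4-yl]-2-oxoethyl}-1,3-dioxolan-4-yl]ethyl formate | O=CO[C@@H](C)[C@H]1OC(C)(C)O[C@H]1CC(=O)c2coc(Cc3cnco3)n2
F5 | step 6 | C5′-hydroxy ketone: analogue of 15 with free OH in place of the tetradecanoate | O[C@@H](C)[C@H]1OC(C)(C)O[C@H]1CC(=O)c2coc(Cc3cnco3)n2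
F6 | step 7 | (2S,3S,4S)-3,4-dihydroxy-6-oxo-6-[2-(1,3-oxazol-5-ylmethyl)-1,3-oxazol-4-yl]hexan-2-yl tetradecanoate | CCCCCCCCCCCCCC(=O)O[C@@H](C)[C@@H](O)[C@@H](O)CC(=O)c1coc(Cc2cnco2)n1
F7 | step 3 | 2,6-dideoxy-3,4-O-isopropylidene-L-lyxo-hexono-1,5-lactone | O=C1C[C@@H]2OC(C)(C)O[C@@H]2[C@H](C)O1
F8 | step 3 | tridecylmagnesium bromide | CCCCCCCCCCCCC[Mg]Br
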